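**Retrosynthetic overview**
1. Feature: in the ring (C1 carbonyl between C2–OMe and C6–heptadecyl, C3–H, C4 carbonyl, C5–H) the oxygens on C2 and C4 are meta to each other and C6 carries the chain, which is the acetate pattern of a stearoyl-primed tetraketide. Only the C1 oxygen lies outside that pattern, and a carboxyl carbon holds its place until late.
2. Quinone ⇒ 2-heptadecyl-4,6-dimethoxyphenol (oxidative demethylation at C4) ⇒ the matching benzaldehyde (aryl-to-oxygen shift) ⇒ methyl 2-heptadecyl-4,6-dihydroxybenzoate.
3. Resorcylate ⇒ methyl 3,5,7-trioxotetracosanoate by a C2-to-C7 aldol that forms the quinone C1–C6 bond and the only ring of the route.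
4. Triketo ester ⇒ trianion of methyl 3,5-dioxohexanoate (from dehydroacetic acid) + methyl stearate.

Key step: step 3

Remark: the target is achiral, so no step has to set configuration; in step 2 the diketo ester 2 is used in excess over 3 because its trianion also has to take up the acidic proton of the product.

**Step 1**
Reactants: 1 dehydroacetic acid (3-acetyl-6-methyl-2H-pyran-2,4(3H)-dione)
Product: 2 methyl 3,5-dioxohexanoate
Conditions: Mg(OMe)2 (2 equiv), MeOH, reflux; cold 2 M HCl
Reagents that add atoms: methanol (CO), supplied as its magnesium alkoxide Mg(OMe)2 ([Mg+2].C[O-].C[O-])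
Why: Lactone methanolysis followed by retro-Claisen loss of the 3-acetyl group as methyl acetate should give the β,δ-diketo ester, whose magnesium chelate shields it from further cleavage or ring closure.

**Step 2**
Reactants: 2 methyl 3,5-dioxohexanoate; 3 methyl stearate (methyl octadecanoate)
Product: 5 methyl 3,5,7-trioxotetracosanoate, via trilithium trianion of methyl 3,5-dioxohexanoate 4 (not isolated)
Conditions: LiN(iPr)2 (3.1 equiv per 2), THF, −78 to 0 °C; then 3 (0.45 equiv) in THF, 0 °C; cold 1 M HCl
Reagents that add atoms: none
Why: Claisen-type C-acylation of a polyanion, in which the terminal C6 carbanion of 4 is the last formed and most nucleophilic site and so should alone attack the ester carbonyl of 3, while the excess of 4 absorbs the acidic proton of the new 5,7-diketone unit.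

**Step 3**
Reactants: 5 methyl 3,5,7-trioxotetracosanoate
Product: 7 methyl 2-heptadecyl-4,6-dihydroxybenzoate, via methyl 2-heptadecyl-2-hydroxy-4,6-dioxocyclohexane-1-carboxylate 6 (not isolated)
Conditions: Cs2CO3 (2 equiv), MeOH–THF 3:1, 0 °C to rt; then HCl in MeOH to pH 1, rt
Reagents that add atoms: none
Why: Carbonate in methanol should turn 5 into its C2,C4-dienolate, whose C2 carbon (activated by the ester and the C3 ketone) adds to the C7 ketone, the only carbonyl then left free, to give aldol 6; acid then removes water and the C3 and C5 carbonyls enolise, so that the ring becomes the benzene ring of 7. The closest known reaction is the biomimetic aldol cyclisation of 3,5,7-triketo esters to 6-substituted resorcylates with mild base followed by acid. The single ring closes in a 6-(enolendo)-exo-trig mode, with the C2=C3 enolate bond inside the new ring and the C7 carbonyl oxygen outside it. The two stereocentres of 6 are not controlled and need not be, since both disappear on aromatisation. The step has to favour the C2-to-C7 aldol over C6-to-C1 Claisen closure (to an acylphloroglucinol), over lactonisation to a 4-hydroxy-2-pyranone and over acid-induced closure to a 4-pyranone: the ketone is the better acceptor and needs no leaving group, a pyranone formed in basic methanol is reopened by methoxide, acid is added only once the carbocycle exists, and aromatisation drains the reversible aldol equilibrium. A weak carbonate base in methanol is preferred to hydroxide so that the methyl ester, which marks the future C1 oxygen, is neither saponified nor pushed into the Claisen path.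

**Step 4**
Reactants: 7 methyl 2-heptadecyl-4,6-dihydroxybenzoate
Product: 8 methyl 2-heptadecyl-4,6-dimethoxybenzoate
Conditions: MeI (5 equiv), K2CO3 (4 equiv), DMF, 40 °C
Reagents that add atoms: iodomethane, CI
Why: Williamson O-methylation of both phenoxides, where the polar aprotic solvent and excess MeI should overcome the hydrogen bond of the 6-OH to the ester.

**Step 5**
Reactants: 8 methyl 2-heptadecyl-4,6-dimethoxybenzoate
Product: 9 (2-heptadecyl-4,6-dimethoxyphenyl)methanol
Conditions: LiAlH4 (1.5 equiv), THF, 0 °C to reflux
Reagents that add atoms: none
Why: Hydride reduction of the ester to the primary alcohol, chosen over a partial reduction because a clean stop at the aldehyde is not to be expected for an ester flanked by an alkyl and a methoxy group.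

**Step 6**
Reactants: 9 (2-heptadecyl-4,6-dimethoxyphenyl)methanol
Product: 10 2-heptadecyl-4,6-dimethoxybenzaldehyde
Conditions: activated MnO2 (15 equiv), CH2Cl2, rt
Reagents that add atoms: none
Why: Benzylic alcohol oxidation with MnO2, which is selective for the electron-rich benzylic position and should stop at the aldehyde.

**Step 7**
Reactants: 10 2-heptadecyl-4,6-dimethoxybenzaldehyde
Product: 12 2-heptadecyl-4,6-dimethoxyphenol, via 2-heptadecyl-4,6-dimethoxyphenyl formate 11 (not isolated)
Conditions: mCPBA (1.3 equiv), CH2Cl2, 0 °C to rt; then K2CO3 (cat.), MeOH, rt, under argon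
Reagents that add atoms: 3-chloroperoxybenzoic acid (mCPBA), OOC(=O)c1cccc(Cl)c1
Why: Baeyer–Villiger (Dakin-type) oxidation, in which the electron-rich 2,4-dimethoxy-6-alkylphenyl group of the peracid adduct should migrate in preference to hydride to give formate 11, which methanolysis converts into the phenol.

**Step 8**
Reactants: 12 2-heptadecyl-4,6-dimethoxyphenol (used at once, without storage)
Product: 13 2-heptadecyl-6-methoxycyclohexa-2,5-diene-1,4-dione (2-heptadecyl-6-methoxy-1,4-benzoquinone)
Conditions: (NH4)2Ce(NO3)6 (2.5 equiv), MeCN–THF–H2O, 0 °C
Reagents that add atoms: water, O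
Why: Oxidative demethylation of a para-methoxyphenol, in which two one-electron oxidations by tetravalent cerium give the phenoxonium ion, water adds at C4 para to the phenol oxygen and the hemiketal loses methanol to the para-quinone, leaving the ortho methoxy group in place.

**Compound list**
1 | dehydroacetic acid (3-acetyl-6-methyl-2H-pyran-2,4(3H)-dione) | CC(=O)C1C(=O)C=C(C)OC1=O | starting material
2 | methyl 3,5-dioxohexanoate | CC(=O)CC(=O)CC(=O)OC | intermediate
3 | methyl stearate (methyl octadecanoate) | CCCCCCCCCCCCCCCCCC(=O)OC | starting material
4 | trilithium trianion of methyl 3,5-dioxohexanoate (C2=C3 and C4=C5 enolates, C6 carbanion) | COC(=O)C=C([O-])C=C([O-])[CH2-].[Li+].[Li+].[Li+] | intermediate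
5 | methyl 3,5,7-trioxotetracosanoate (drawn as the triketo tautomer) | CCCCCCCCCCCCCCCCCC(=O)CC(=O)CC(=O)CC(=O)OC | intermediate
6 | methyl 2-heptadecyl-2-hydroxy-4,6-dioxocyclohexane-1-carboxylate (aldol adduct; C1 and C2 not controlled, diastereomer mixture, so no descriptors) | CCCCCCCCCCCCCCCCCC1(O)CC(=O)CC(=O)C1C(=O)OC | intermediate
7 | methyl 2-heptadecyl-4,6-dihydroxybenzoate | COC(=O)c1c(O)cc(O)cc1CCCCCCCCCCCCCCCCC | intermediate
8 | methyl 2-heptadecyl-4,6-dimethoxybenzoate | COC(=O)c1c(OC)cc(OC)cc1CCCCCCCCCCCCCCCCC | intermediate
9 | (2-heptadecyl-4,6-dimethoxyphenyl)methanol | OCc1c(OC)cc(OC)cc1CCCCCCCCCCCCCCCCC | intermediate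
10 | 2-heptadecyl-4,6-dimethoxybenzaldehyde | O=Cc1c(OC)cc(OC)cc1CCCCCCCCCCCCCCCCC | intermediate
11 | 2-heptadecyl-4,6-dimethoxyphenyl formate | O=COc1c(OC)cc(OC)cc1CCCCCCCCCCCCCCCCC | intermediate
12 | 2-heptadecyl-4,6-dimethoxyphenol | Oc1c(OC)cc(OC)cc1CCCCCCCCCCCCCCCCC | intermediate
13 | 2-heptadecyl-6-methoxycyclohexa-2,5-diene-1,4-dione | CCCCCCCCCCCCCCCCCC1=CC(=O)C=C(OC)C1=O | target

Total step count: 8
Longest linear sequence: 8 steps (1 to 13); 3 enters at step 2.

**Steps most likely to fail**

Step 3. The C6 carbanion may close onto the ester carbonyl, the C5 enol oxygen may lactonise onto the ester, or methoxide may cleave the chain by retro-Claisen attack before the aldol is complete. The fallback removes the ester as an acyl donor by running the aldol on the free acid; it sets out from 3 and comes back at 8. The dianion of pentane-2,4-dione (NaH, then n-BuLi, THF, 0 °C) is acylated at its terminal carbon with 3 to give tricosane-2,4,6-trione F1. Its trianion (LiN(iPr)2, 3 equiv, THF, 0 °C) is carboxylated at the terminal methyl group with CO2 to give 3,5,7-trioxotetracosanoic acid F2. In aqueous NaHCO3–THF the carboxylate cannot be attacked by the C6 carbanion or by an enol oxygen, so only the C2-to-C7 aldol remains and should give 2-heptadecyl-4,6-dihydroxybenzoic acid F3. Exhaustive methylation of the acid and both phenols (MeI, K2CO3, DMF) then gives 8.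

Step 2. Proton transfer from the α-CH2 of 3 or from the newly formed, more acidic product to trianion 4, and side reactions of the released methoxide, may stall the acylation. The fallback changes the acyl donor to an amide whose tetrahedral adduct survives until quench; it sets out from 3 and comes back at 5. Ester 3 is converted with MeNH(OMe)·HCl and i-PrMgCl (THF, −20 °C) into N-methoxy-N-methyloctadecanamide F4. Trianion 4 (1.2 equiv) is then acylated with F4; the chelated adduct releases no acidic ketone in the flask and the amide α-CH2 is less acidic than that of the ester, so acidic quench should give 5.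

Step 8. The one-electron oxidant may over-oxidise or nitrate the very electron-rich ring, couple two phenoxyl radicals, or remove the ortho instead of the para methyl group. The fallback uses a two-electron oxidation through a quinone monoketal; it sets out from 12 and comes back at 13. Phenol 12 with PhI(OAc)2 in MeOH at 0 °C should take up methanol at C4 to give 2-heptadecyl-4,4,6-trimethoxycyclohexa-2,5-dien-1-one F5, and dilute aqueous HCl in THF hydrolyses the ketal to 13.

**Further compounds**
F1 | step 3 | tricosane-2,4,6-trione | CCCCCCCCCCCCCCCCCC(=O)CC(=O)CC(C)=O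
F2 | step 3 | 3,5,7-trioxotetracosanoic acid | CCCCCCCCCCCCCCCCCC(=O)CC(=O)CC(=O)CC(=O)O
F3 | step 3 | 2-heptadecyl-4,6-dihydroxybenzoic acid | OC(=O)c1c(O)cc(O)cc1CCCCCCCCCCCCCCCCC
F4 | step 2 | N-methoxy-N-methyloctadecanamide | CCCCCCCCCCCCCCCCCC(=O)N(C)OC
F5 | step 8 | 2-heptadecyl-4,4,6-trimethoxycyclohexa-2,5-dien-1-one | CCCCCCCCCCCCCCCCCC1=CC(OC)(OC)C=C(OC)C1=O
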